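1. I started from the reading at 30 min: the question for these flasks was whether their last molecules of acidic substrate had time to react by then.

| flask | acidic substrate | free base | electrophile | remark | time |
|---|---|---|---|---|---|
| grey | 0.30 M | 1.8 M | 1.3 M | run made earlier |  |
| Thursday's | 0.30 M | 1.23 M | 1.30 M |  | 30 min |
| Saturday's | 0.60 M | 1.23 M | 1.30 M |  | 30 min |
| Friday's | 1.2 M | 1.23 M | 1.30 M |  | 30 min |

grey run (percent of the acidic substrate charged): time / min: target / % = 0.500: 88.0; 1.50: 99.7; 3.00: 99.0; 5.00: 99.4; 6.00: 99.8; 8.00: 99.8; 10.0: 99.9

(standard deviation of a reading: 0.5 percentage points)

- what was read earlier has a scatter of 0.5 percentage points, one standard deviation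
- "hardly changes" means that all values lie within two and a half points (for a concentration: within two and a half percent of the largest)
- no earlier run changes the charge of free base; that part of a forecast is a guess

* [target] at the end for Thursday's, Saturday's, Friday's, in this order
* how the row runs (rises, then falls / falls all the way / hardly changes / rises all the way / falls, then rises)

2. The grey run showed 88.0 % target at 0.500 min. Treating that as simple decay gave a pseudo-first-order constant, the chance per minute that one substrate molecule reacts, of 4.24 min⁻¹. Later readings held near 99.8 %, so the grey run showed no decay of the target within its scatter.

3. No earlier run varies the free base, so this step was a guess. I took that constant as proportional to free base and to electrophile, and assumed each reacting molecule uses one of each.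

4. The last substrate molecule then meets the spares, the charges minus the substrate charge. So I defined the closing lifetime as one over the constant scaled to those spares.

5. Friday's acidic substrate was the limiting reagent by charge, 1.2 M against 1.23 M of free base and 1.30 M of electrophile. Its spares were 0.0300 M and 0.100 M, which gave 184 min, longer than the reading time.

6. Thursday's closing lifetime was 0.593 min and Saturday's 1.25 min, both far shorter than the reading time. I expected 0.30 M and 0.60 M of target there.

7. For Friday's flask, leaving the spares out, the rate goes as the cube of what remains, which leaves 0.0959 M of substrate. On the same guess the spares reduce that, so my reckoning gave at least 1.10 M of target in Friday's flask and a row that rises.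

8. The forecast, a point inside my limit rather than a number I reckoned, gave 0.3 M, 0.6 M, 1.16 M, rises all the way, and said “the tail will be slow if the rate depends on both”.

9. The flasks gave 0.300 M, 0.600 M, 1.16 M, rises all the way.

    acidic substrate + anion → side product (k = 7.30 × 10⁻⁵ L mol⁻¹ s⁻¹)
    acidic substrate + free base ⇌ protonated base + anion, settled at all times (K = 0.910)
    electrophile + anion → target (k = 0.0780 L mol⁻¹ s⁻¹)

Friday's closing lifetime of 184 min stood above the reading time of 30 min, and at that reading 2.8 % of Friday's acidic substrate was still there, falling to 0.0631 % after 300 min. Saturday's closing lifetime of 1.25 min was shorter than 15.0 min, and by that time Saturday's acidic substrate stood at 0 %.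

All runs are simulated with made-up constants; noise was put on by code.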